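**Retrosynthetic overview**

1. Both C6–C3 halves come from aldehyde 1 and vinylmagnesium bromide 2 through racemic allylic alcohol 3; resolved epoxy alcohol 4 (carries C7) and cinnamyl bromide 5, both made from 3, are joined at the C7–O–C9' ether bond in epoxy ether 6.
2. Key disconnection: C8–C8' and C7'–O of a furofuran; forward, 6 closes both tetrahydrofuran rings in one flask (radical 5-exo closure to 7, iodination to 8, O-alkylation to furofuran 9).
3. Ring order: ring A (O, C7, C8, C8', C9'; the ring kept in the target) first, ring B (O, C9, C8, C8', C7') directly after it in the same operation.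
4. Last disconnection: the C9–OH / C7'H2 pair of the target is one benzylic C–O bond of C2-symmetric 9; hydrogenolysis removes both benzyl groups (10) and opens ring B to give target 11.
5. Stereochemistry: only C7 comes from a reagent (kinetic resolution, step 2); C8, C8' and the temporary C7' centre follow from C7 in the cascade.

Assumption: 1 is bought as such (catalogue compound); lignan numbering (C7–C9, C7'–C9') is used for all intermediates.

**Route**

Step 1
Reactants: 1 4-(benzyloxy)-3,5-dimethoxybenzaldehyde; 2 vinylmagnesium bromide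
Product: 3 rac-1-[4-(benzyloxy)-3,5-dimethoxyphenyl]prop-2-en-1-ol
Conditions: CH2=CHMgBr (1.2 equiv), THF, 0 °C; aq. NH4Cl
Reagents that add atoms: vinylmagnesium bromide (2), C=C[Mg]Br
Why: Grignard 1,2-addition to the aldehyde gives the racemic secondary allylic alcohol, and no stereocontrol is needed because C7 is set in step 2 and erased in step 3.

Step 2
Reactants: 3 rac-1-[4-(benzyloxy)-3,5-dimethoxyphenyl]prop-2-en-1-ol
Product: 4 (R)-[4-(benzyloxy)-3,5-dimethoxyphenyl][(2S)-oxiran-2-yl]methanol (erythro)
Conditions: Ti(O-i-Pr)4 (15 mol%), D-(−)-diisopropyl tartrate (20 mol%), t-BuOOH (0.45 equiv), 4 Å MS, CH2Cl2, −20 °C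
Reagents that add atoms: tert-butyl hydroperoxide, CC(C)(C)OO
Why: Sharpless asymmetric epoxidation run as a kinetic resolution: with the D-(−)-tartrate the (S)-enantiomer of 3 (the one with the target's C7 arrangement) is epoxidised fast to the erythro epoxy alcohol, the (R)-enantiomer of 3 is left behind, and the oxirane centre is irrelevant later because C8 becomes a planar radical in step 5.

Step 3
Reactants: 3 rac-1-[4-(benzyloxy)-3,5-dimethoxyphenyl]prop-2-en-1-ol (fresh racemate or the (R)-enriched 3 left over from step 2)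
Product: 5 2-(benzyloxy)-5-[(1E)-3-bromoprop-1-en-1-yl]-1,3-dimethoxybenzene
Conditions: PBr3 (0.4 equiv), Et2O, 0 °C; used crude at once
Reagents that add atoms: phosphorus tribromide, BrP(Br)Br
Why: Bromination with allylic transposition (SN1'/SN2' through the aryl-stabilised allyl cation) gives the conjugated (E)-cinnamyl bromide under thermodynamic control, and since the carbinol centre is destroyed the unwanted enantiomer from step 2 is used up here.

Step 4
Reactants: 4 (R)-[4-(benzyloxy)-3,5-dimethoxyphenyl][(2S)-oxiran-2-yl]methanol; 5 2-(benzyloxy)-5-[(1E)-3-bromoprop-1-en-1-yl]-1,3-dimethoxybenzene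
Product: 6 2-(benzyloxy)-5-[(R)-{[(2E)-3-(4-(benzyloxy)-3,5-dimethoxyphenyl)prop-2-en-1-yl]oxy}[(2S)-oxiran-2-yl]methyl]-1,3-dimethoxybenzene
Conditions: NaH (1.2 equiv, added last), Bu4NI (cat.), THF–DMF, 0 °C to rt
Reagents that add atoms: none
Why: Williamson ether synthesis (SN2 at the primary allylic bromide); the alkoxide of 4 is generated in the presence of 5 at 0 °C so that it is trapped before Payne rearrangement, and C7 is not touched.

Step 5
Reactants: 6 2-(benzyloxy)-5-[(R)-{[(2E)-3-(4-(benzyloxy)-3,5-dimethoxyphenyl)prop-2-en-1-yl]oxy}[(2S)-oxiran-2-yl]methyl]-1,3-dimethoxybenzene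
Product: 9 (7S,8R,7'S,8'R)-4,4'-di-O-benzylsyringaresinol, via bis-titanocene intermediate 7 (not isolated), via benzylic iodide 8 (not isolated)
Conditions: Cp2TiCl (2.5 equiv; preformed from Cp2TiCl2 and Zn dust in THF, decanted), THF, rt, slow addition; then I2 (1.3 equiv), rt
Reagents that add atoms: none
Why: Nugent–RajanBabu reductive epoxide opening by Cp2TiCl (trivalent titanium) gives the C8 radical, which closes ring A by 5-exo-trig addition to the cinnamyl alkene through a Beckwith–Houk chair transition state with the C7 aryl pseudo-equatorial (C8 substituent trans to the aryl, C8 and C8' substituents cis); a second Cp2TiCl captures the benzylic C7' radical, iodinolysis gives the benzylic iodide, and the C9 titanium alkoxide displaces it (intramolecular Williamson closure) to form ring B as the cis-fused exo-aryl furofuran, which only the 8,8'-cis isomer can do.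

Step 6
Reactants: 9 (7S,8R,7'S,8'R)-4,4'-di-O-benzylsyringaresinol
Product: 11 (+)-(7S,8R,8'R)-5,5'-dimethoxylariciresinol, via (+)-syringaresinol 10 (not isolated)
Conditions: H2 (1 atm), 10% Pd/C, THF–MeOH, rt; stopped after uptake of 3 equiv H2 (HPLC control)
Reagents that add atoms: none
Why: Catalytic hydrogenolysis removes both O-benzyl groups and then cleaves one benzylic C–O bond of the C2-symmetric furofuran (either one gives the same product), turning C7' into the benzyl CH2 and C9 into the CH2OH while C7, C8 and C8' stay as set.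

**Compound list**

1 | 4-(benzyloxy)-3,5-dimethoxybenzaldehyde | COc1cc(C=O)cc(OC)c1OCc1ccccc1 | starting material
2 | vinylmagnesium bromide | C=C[Mg]Br | starting material
3 | rac-1-[4-(benzyloxy)-3,5-dimethoxyphenyl]prop-2-en-1-ol (racemate) | COc1cc(C(O)C=C)cc(OC)c1OCc1ccccc1 | intermediate
4 | (R)-[4-(benzyloxy)-3,5-dimethoxyphenyl][(2S)-oxiran-2-yl]methanol | O[C@H](c1cc(OC)c(OCc2ccccc2)c(OC)c1)[C@@H]1CO1 | intermediate
5 | 2-(benzyloxy)-5-[(1E)-3-bromoprop-1-en-1-yl]-1,3-dimethoxybenzene | COc1cc(/C=C/CBr)cc(OC)c1OCc1ccccc1 | intermediate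
6 | (E)-cinnamyl ether of 4: carbinol carbon (C7) R, oxirane carbon (C8) S; same spatial arrangement at C7 as 7S in the target | COc1cc(/C=C/CO[C@H](c2cc(OC)c(OCc3ccccc3)c(OC)c2)[C@@H]2CO2)cc(OC)c1OCc1ccccc1 | intermediate
7 | ring A tetrahydrofuran with Cp2TiCl on C7' and Cp2Ti(Cl)–O on C9 (C7, C8, C8' as in the target, C7' undefined; Cp drawn σ-bound; not isolated) | COc1cc(cc(OC)c1OCc1ccccc1)C([Ti](Cl)(C1C=CC=C1)C1C=CC=C1)[C@H]1CO[C@H](c2cc(OC)c(OCc3ccccc3)c(OC)c2)[C@H]1CO[Ti](Cl)(C1C=CC=C1)C1C=CC=C1 | intermediate
8 | ring A tetrahydrofuran with iodide on C7' and Cp2Ti(Cl)–O on C9 (C7' undefined; not isolated) | COc1cc(cc(OC)c1OCc1ccccc1)C(I)[C@H]1CO[C@H](c2cc(OC)c(OCc3ccccc3)c(OC)c2)[C@H]1CO[Ti](Cl)(C1C=CC=C1)C1C=CC=C1 | intermediate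
9 | (7S,8R,7'S,8'R)-4,4'-di-O-benzylsyringaresinol = (1S,3aR,4S,6aR)-1,4-bis[4-(benzyloxy)-3,5-dimethoxyphenyl]tetrahydro-1H,3H-furo[3,4-c]furan | COc1cc(cc(OC)c1OCc1ccccc1)[C@@H]1[C@H]2CO[C@H](c3cc(OC)c(OCc4ccccc4)c(OC)c3)[C@H]2CO1 | intermediate
10 | (+)-syringaresinol, (7S,8R,7'S,8'R) (not isolated) | COc1cc(cc(OC)c1O)[C@@H]1[C@H]2CO[C@H](c3cc(OC)c(O)c(OC)c3)[C@H]2CO1 | intermediate
11 | (+)-(7S,8R,8'R)-5,5'-dimethoxylariciresinol | COc1cc(C[C@H]2CO[C@H](c3cc(OC)c(O)c(OC)c3)[C@H]2CO)cc(OC)c1O | target

**Step count and risks**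

Total step count: 6. Longest linear sequence: 5 steps (1 → 3 → 4 → 6 → 9 → 11); step 3 is the side branch.

The three steps most likely to fail are steps 5, 6 and 2.

**Step 5 (bicyclisation).** Three things can go wrong: deoxygenation of the epoxide competes with ring closure, the ring A diastereoselectivity is moderate, and the benzylic radical may be reduced instead of intercepted so that ring B never closes. The fallback sets out from 6 and comes back at 11. The titanocene step is run with a proton quench instead of iodine (Cp2TiCl, THF, rt; then aq. NaH2PO4), which gives the monocyclic (7S,8R,8'R)-4,4'-di-O-benzyl-5,5'-dimethoxylariciresinol F3 directly. Its two benzyl ethers are then removed by a short hydrogenolysis (H2, Pd/C, EtOAc, rt), which is much faster than cleavage of the 2-aryl tetrahydrofuran, to give 11.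

**Step 6 (partial hydrogenolysis).** The second ring can open as well, and stopping at exactly one ring opening may be unreliable. The fallback sets out from 9 and comes back at 11. The hydrogenolysis is driven to completion (H2, 4 atm, Pd/C, MeOH), which gives the C2-symmetric (8R,8'R)-5,5'-dimethoxysecoisolariciresinol F4 with no selectivity problem. Ring A is then re-closed oxidatively with 1.0 equiv DDQ in dioxane at rt: one syringyl phenol is oxidised to the p-quinone methide at C7, and the C9' hydroxyl adds to it (5-exo). The 7,8-trans product expected to predominate is 11, and because F4 is C2-symmetric either end gives the same compound.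

**Step 2 (epoxidative kinetic resolution).** A terminal vinyl group reacts slowly, and the ee of the product epoxy alcohol depends on the selectivity factor and on stopping below 50% conversion. Crystallisation of C2-symmetric 9 offers a later chance to raise the ee, but if the resolution itself is poor the fallback sets out from 3 and comes back at 4. Racemic 3 is acylated with vinyl acetate and immobilised Candida antarctica lipase B in MTBE at 30 °C. The enzyme acetylates the (R)-enantiomer to (R)-1-[4-(benzyloxy)-3,5-dimethoxyphenyl]prop-2-en-1-yl acetate F2 and leaves (S)-1-[4-(benzyloxy)-3,5-dimethoxyphenyl]prop-2-en-1-ol F1. F1 is separated and epoxidised under matched, non-resolving conditions (Ti(O-i-Pr)4, D-(−)-diisopropyl tartrate, t-BuOOH, CH2Cl2, −20 °C) to give 4.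

**Further compounds**

F1 | step 2 | (S)-1-[4-(benzyloxy)-3,5-dimethoxyphenyl]prop-2-en-1-ol | O[C@H](c1cc(OC)c(OCc2ccccc2)c(OC)c1)C=C
F2 | step 2 | (R)-1-[4-(benzyloxy)-3,5-dimethoxyphenyl]prop-2-en-1-yl acetate | CC(=O)O[C@@H](c1cc(OC)c(OCc2ccccc2)c(OC)c1)C=C
F3 | step 5 | (7S,8R,8'R)-4,4'-di-O-benzyl-5,5'-dimethoxylariciresinol | COc1cc(C[C@H]2CO[C@H](c3cc(OC)c(OCc4ccccc4)c(OC)c3)[C@H]2CO)cc(OC)c1OCc1ccccc1
F4 | step 6 | (8R,8'R)-5,5'-dimethoxysecoisolariciresinol | COc1cc(C[C@@H](CO)[C@H](CO)Cc2cc(OC)c(O)c(OC)c2)cc(OC)c1O
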